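(All runs were generated by integration with made-up constants, noise included.)

At 8.00 min, Thursday's flask shows Xa and Dx together at 17.7% of the J charged, and the other 82.3% is unread. You need not place it to get the ratio.

| flask | J | Z | X | remark | time |
|---|---|---|---|---|---|
| Thursday's | 1 M | 2.5 M | 1.2 M | the very flask that is asked about, followed so far |  |
| flask | 1.0 M | 2.50 M | 1.20 M |  | 20 min |

Thursday's run (percent of the J charged)

| time / min | Xa / % | Dx / % |
|---|---|---|
| 2.00 | 3.1 | 3.1 |
| 4.00 | 7.8 | 1.7 |
| 6.00 | 8.4 | 3.1 |
| 8.00 | 12.6 | 5.1 |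

(standard deviation of a reading: 1 percentage point)

- what was read earlier has a scatter of 1 percentage point, one standard deviation
- candidate steps: J -> Q; Z + Q -> Dx; X + Q -> Xa; Q -> G; Z -> D; J <-> E

- ratio of Xa to Dx at 30 s
- ratio of Xa to Dx at 20 min
- which of Xa and Dx there is more of at 20 min

Among the candidate steps, J gives Q, and Q goes on with Z to Dx, with X to Xa, or by itself to G. Z may turn into D, and J may pass reversibly into E. The two product rates are kZ[Z][Q] and kX[X][Q], with k a rate constant and brackets concentrations, so [Q] cancels from their quotient. Integrated with [X] and [Z] held at their charges, this gives Xa/Dx = s[X]/[Z]. The summed readings of Thursday's flask give a ratio of 2.45, read through a scatter of 1 percentage point, so the selectivity factor s, kX over kZ, reads as 5.11.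

Now turn the settings by hand. By this quotient, with the other charge held, more X raises the ratio in proportion, and more Z lowers it in proportion. The charge of J does not enter the quotient. Time enters through the drift of [X]/[Z]: X is spent on Xa, and Z on Dx and on D, if that step runs. My own reckoning for Thursday's flask is 2.45 at 30 s, lower than the forecast's figure, with a rise to expect by 20 min if Z turns into D.

The forecast holds that “the ratio should follow kX[X]/kZ[Z]”. It gives 2.7 at 30 s, 2.4 at 20 min, and Xa ahead.

The simulation of Thursday's flask gives 2.87 and 3.29, with Xa ahead at 18.4% against 5.61% of Dx.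

    J → Q (k = 7.52 × 10⁻⁴ s⁻¹)
    Z + Q → Dx (k = 0.0688 M⁻¹ s⁻¹)
    X + Q → Xa (k = 0.410 M⁻¹ s⁻¹)
    Q → G (k = 0.202 s⁻¹)
    Z → D (k = 5.65 × 10⁻⁴ s⁻¹)
    J ⇌ E (K = 8.90, k = 0.00155 s⁻¹)

The ratio in Thursday's flask climbs with the hour of the reading: it is 3.29 at 20 min and 5.81 at 200 min. Part of this comes from Z turning into D: the run without that step gives 2.68 at 20 min. At 20 min, Z stands at 49.4% of its charge and X at 84.6%, so s gives a momentary quotient of 4.21, and the accumulated ratio trails it. In the neighbour with 0.30 M of X, s gives 0.613. That neighbour computes to 0.716 at 30 s and 0.782 at 20 min, with Dx at 9.88% ahead of Xa at 7.73%.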